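**Retrosynthetic overview**
- The γ-lactone is closed last by oxidative lactonisation of the O6/O12 diol, after C14 acylation, C9 acetylation and chelation-controlled reduction of a C9 ketone.
- Feature: O9–C9, the C8–C9 bond and the C4=C5 olefin form a 3-oxy-1,5-diene (C7=C8–C9(O)–C4–C5=C6) once C6–C7 is cut, and the cis C1=C10 olefin lies inside a cyclohexene made of C9, C10, C1, C2, C3 and C4.
- Key disconnection: the ten-membered ring comes from a cis-1,6-dialkenyl-6-methylcyclohex-2-en-1-ol by anionic oxy-Cope ring expansion (C6–C7 made, C4–C9 broken) with hydroxylation of the C8=C9 enolate in the same flask. The oxygen should enter 8R and is inverted to 8S before C9 is reduced.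
- The cyclohexenol comes from an enone keto ester (asymmetric α-methylation, dehydrogenation, Baylis–Hillman) and an E-dienyl metal; the ester is then taken to the aldehyde, the E-vinyl iodide and the E-PMB enol ether.
- Ring order: cyclohexene (from the keto ester), then the ten-membered carbocycle, then the γ-lactone.

Key step: step 15

Remark on numbering: ring-expanded compounds are named on the germacrane skeleton (C1=C10 with C14 on C10, C4=C5 with C15 on C4, O on C6, C7 carrying C11(=C13)–C12, then C8 and C9).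
Abbreviations: TBDPS = tert-butyldiphenylsilyl, PMB = 4-methoxybenzyl, TMS = trimethylsilyl, MOM = methoxymethyl.
Assumption: in the auxiliary-directed methylation of step 2 the sense of induction follows the donor additive and the valine enantiomer, and the pairing that gives the S keto ester is used.

Step 1
Reactants: 1 ethyl 2-oxocyclohexane-1-carboxylate; 2 tert-butyl D-valinate
Product: 3 ethyl 2-{[(2R)-1-tert-butoxy-3-methyl-1-oxobutan-2-yl]amino}cyclohex-1-ene-1-carboxylate
Conditions: BF3·OEt2 (cat.), benzene, reflux, azeotropic removal of water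
Reagents that add atoms: none
Why: Acid-catalysed condensation of the β-keto ester with the primary amine should give the conjugated, hydrogen-bonded β-enamino ester, with no new stereocentre and the valine centre untouched.

Step 2
Reactants: 3 β-enamino ester
Product: 6 ethyl (1S)-1-methyl-2-oxocyclohexane-1-carboxylate, via lithio enamine 4 (not isolated), via methylated imine 5 (not isolated)
Conditions: LiN(iPr)2, toluene, HMPA (1 equiv), −78 °C; MeI; then 1 M aq HCl, rt
Reagents that add atoms: iodomethane, CI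
Why: Chiral lithio-enamine (aza-enolate) alkylation, in which lithium is held by the enamine nitrogen and the valine ester carbonyl and, with HMPA as the donor additive, iodomethane enters on the Re face to set the quaternary centre S, after which acid hydrolysis of imine 5 releases the auxiliary.

Step 3
Reactants: 6 ethyl (1S)-1-methyl-2-oxocyclohexane-1-carboxylate
Product: 7 ethyl (1S)-1-methyl-2-oxocyclohex-3-ene-1-carboxylate
Conditions: IBX (2 equiv), DMSO/toluene 1:2, 70 °C
Reagents that add atoms: none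
Why: IBX-mediated dehydrogenation of the ketone through its enol can only run toward the CH2–CH2 side because the other α-carbon is quaternary, so a single enone should result with the stereocentre untouched.

Step 4
Reactants: 7 ethyl (1S)-1-methyl-2-oxocyclohex-3-ene-1-carboxylate
Product: 8 ethyl (1S)-3-(hydroxymethyl)-1-methyl-2-oxocyclohex-3-ene-1-carboxylate
Conditions: 37% aq HCHO, DMAP (0.2 equiv), THF, rt
Reagents that add atoms: formaldehyde, C=O
Why: Morita–Baylis–Hillman reaction, in which DMAP adds reversibly to the unhindered β-carbon, the resulting enolate is hydroxymethylated at the α-carbon and DMAP is expelled.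

Step 5
Reactants: 8 ethyl (1S)-3-(hydroxymethyl)-1-methyl-2-oxocyclohex-3-ene-1-carboxylate
Product: 9 ethyl (1S)-1-methyl-2-oxo-3-[(TBDPS-oxy)methyl]cyclohex-3-ene-1-carboxylate
Conditions: TBDPSCl, imidazole, CH2Cl2, rt
Reagents that add atoms: tert-butyl(chloro)diphenylsilane, CC(C)(C)[Si](Cl)(c1ccccc1)c1ccccc1
Why: Silylation of the primary allylic alcohol gives a silyl ether that should withstand the organometallic, hydride, amide-base and oxidative steps up to step 21.

Step 6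
Reactants: 10 2-bromoprop-2-en-1-ol
Product: 11 2-bromoprop-2-en-1-yl 4-methoxybenzyl ether
Conditions: NaH, PMBCl, Bu4NI (cat.), THF, 0 °C to rt
Reagents that add atoms: 4-methoxybenzyl chloride, COc1ccc(CCl)cc1
Why: Williamson etherification of the primary alkoxide, with PMB chosen for O12 so that it can later be removed together with the O6 PMB ether in one oxidation.

Step 7
Reactants: 11 2-bromoprop-2-en-1-yl 4-methoxybenzyl ether; 12 (E)-1,2-bis(tributylstannyl)ethene
Product: 13 tributyl[(1E)-3-[(PMB-oxy)methyl]buta-1,3-dien-1-yl]stannane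
Conditions: Pd(PPh3)4 (5 mol %), toluene, 90 °C, 12 in twofold excess
Reagents that add atoms: none
Why: Stille cross-coupling of the vinyl bromide with one tin terminus of the bis-stannane on zerovalent palladium, with the excess of 12 suppressing double coupling and the E geometry retained.

Step 8
Reactants: 13 tributyl[(1E)-3-[(PMB-oxy)methyl]buta-1,3-dien-1-yl]stannane; 9 ethyl (1S)-1-methyl-2-oxo-3-[(TBDPS-oxy)methyl]cyclohex-3-ene-1-carboxylate
Product: 16 ethyl (1S,2S)-2-hydroxy-1-methyl-2-[(1E)-3-[(PMB-oxy)methyl]buta-1,3-dien-1-yl]-3-[(TBDPS-oxy)methyl]cyclohex-3-ene-1-carboxylate, via dienyllithium 14 (not isolated), via dienylmagnesium bromide 15 (not isolated)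
Conditions: n-BuLi, THF, −78 °C; MgBr2·OEt2, Et2O, −78 °C; then 9, −78 to −40 °C; aq NH4Cl
Reagents that add atoms: none
Why: Tin–lithium exchange with retention and then chelation-controlled 1,2-addition of the dienyl Grignard reagent, in which magnesium bridges the ketone and ester carbonyls, holds the ester in the carbonyl plane and the methyl pseudoaxial, so that the dienyl group should enter anti to methyl and set the carbinol centre with OH cis to CH3 and the dienyl cis to the ester arm.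

Step 9
Reactants: 16 tertiary alcohol
Product: 17 ethyl (1S,2S)-1-methyl-2-[(1E)-3-[(PMB-oxy)methyl]buta-1,3-dien-1-yl]-3-[(TBDPS-oxy)methyl]-2-(TMS-oxy)cyclohex-3-ene-1-carboxylate
Conditions: TMSOTf, 2,6-lutidine, CH2Cl2, −78 °C
Reagents that add atoms: trimethylsilyl triflate, C[Si](C)(C)OS(=O)(=O)C(F)(F)F
Why: O-Silylation of the tertiary alcohol blocks retro-aldol cleavage at the aldehyde stage and premature alkoxide chemistry under the hot carbonate of step 13.

Step 10
Reactants: 17 TMS-protected ester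
Product: 18 {(1R,2R)-1-methyl-2-[(1E)-3-[(PMB-oxy)methyl]buta-1,3-dien-1-yl]-3-[(TBDPS-oxy)methyl]-2-(TMS-oxy)cyclohex-3-en-1-yl}methanol
Conditions: iBu2AlH (3 equiv), CH2Cl2, −78 to 0 °C; aq potassium sodium tartrate
Reagents that add atoms: none
Why: Hydride reduction of the neopentyl-type ester to the primary alcohol, with the silyl and PMB ethers inert.

Step 11
Reactants: 18 primary alcohol
Product: 19 (1S,2S)-1-methyl-2-[(1E)-3-[(PMB-oxy)methyl]buta-1,3-dien-1-yl]-3-[(TBDPS-oxy)methyl]-2-(TMS-oxy)cyclohex-3-ene-1-carbaldehyde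
Conditions: Dess–Martin periodinane, NaHCO3, CH2Cl2, 0 °C to rt
Reagents that add atoms: none
Why: Buffered Dess–Martin oxidation should give the non-enolisable aldehyde without touching the acid-sensitive tertiary allylic silyl ether.

Step 12
Reactants: 19 aldehyde
Product: 20 (5R,6R)-5-[(E)-2-iodoethenyl]-5-methyl-6-[(1E)-3-[(PMB-oxy)methyl]buta-1,3-dien-1-yl]-1-[(TBDPS-oxy)methyl]-6-(TMS-oxy)cyclohex-1-ene
Conditions: CrCl2 (6 equiv), CHI3 (2 equiv), THF/dioxane, 0 °C to rt
Reagents that add atoms: iodoform, IC(I)I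
Why: Takai olefination with the gem-dichromium species from iodoform should convert the aldehyde into the E vinyl iodide.

Step 13
Reactants: 20 E vinyl iodide; 21 4-methoxybenzyl alcohol
Product: 22 (5R,6R)-5-methyl-5-[(E)-2-(PMB-oxy)ethenyl]-6-[(1E)-3-[(PMB-oxy)methyl]buta-1,3-dien-1-yl]-1-[(TBDPS-oxy)methyl]-6-(TMS-oxy)cyclohex-1-ene
Conditions: CuI (10 mol %), 3,4,7,8-tetramethyl-1,10-phenanthroline (20 mol %), Cs2CO3, toluene, 80 °C
Reagents that add atoms: none
Why: Copper-catalysed Ullmann-type C–O cross-coupling of the vinyl iodide with the primary benzylic alcohol should proceed with retention of the E geometry and give the enol ether that becomes O6.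

Step 14
Reactants: 22 TMS-protected enol ether
Product: 23 (1R,6R)-6-methyl-6-[(E)-2-(PMB-oxy)ethenyl]-1-[(1E)-3-[(PMB-oxy)methyl]buta-1,3-dien-1-yl]-2-[(TBDPS-oxy)methyl]cyclohex-2-en-1-ol
Conditions: K2CO3, MeOH, 0 °C to rt
Reagents that add atoms: none
Why: Base-catalysed methanolysis should cleave the tertiary trimethylsilyl ether selectively and release the oxy-Cope substrate, leaving the TBDPS ether, both PMB ethers and the enol ether intact.

Step 15
Reactants: 23 cis-dialkenyl cyclohexenol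
Product: 26 (1(10)Z,4Z,6R,7R,8R)-8-hydroxy-6,12-bis(PMB-oxy)-14-(TBDPS-oxy)germacra-1(10),4,11(13)-trien-9-one, via potassium alkoxide 24 (not isolated), via ring-E potassium enolate 25 (not isolated)
Conditions: KN(SiMe3)2 (1.2 equiv), 18-crown-6 (1.5 equiv), THF, −78 to 0 °C; cool to −78 °C; 3-phenyl-2-(phenylsulfonyl)oxaziridine (1.5 equiv); aq NH4Cl at −78 °C
Reagents that add atoms: 3-phenyl-2-(phenylsulfonyl)oxaziridine, O=S(=O)(c1ccccc1)N1OC1c1ccccc1
Why: Deprotonation gives the crown-separated alkoxide 24, whose C4–C9 bond is weakened by the oxyanion, and a chair [3,3] shift across C7=C8–C9–C4–C5=C6 makes C6–C7, breaks C4–C9 and delivers enolate 25, which the N-sulfonyloxaziridine hydroxylates at C8 (anionic oxy-Cope rearrangement followed by enolate oxidation, both known, run here in one flask). The ten-membered ring is closed by a four-atom ring expansion of the cyclohexene inside a six-centre transition state and not by end-to-end cyclisation, and the cis C1=C10 olefin is carried over from the six-membered ring. C6 and C7 are set by the chair in which both E termini (the PMB-oxy group on C6 and C11 on C7) and C10 are equatorial and C3 is axial, which trades the C4 and C9 centres for 6R,7R and leaves C3 cis to C6 on the new C4=C5 bond (Z). C8 is set by peripheral attack on the ring-E enolate as it leaves this chair: the only open face is anti to the C6–C7 bond and syn to the axial H7, so the oxygen should arrive trans to the C7 arm (8R), whereas the 8S centre of the target lies on the transannular face and is therefore made by inversion in steps 16 and 17. The step needs the chair with C10 equatorial and not the alternative chair with C10 and CH3 axial, which would give the 4E isomer with inverted C6 and C7; this is secured by the bulk of the fully substituted C10 with its CH2O-TBDPS group against the small oxyanion and by the cis relation of the two alkenyl groups fixed in step 8.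

Step 16
Reactants: 26 8R α-ketol
Product: 27 (1(10)Z,4Z,6R,7S,8S)-8-(4-nitrobenzoyloxy)-6,12-bis(PMB-oxy)-14-(TBDPS-oxy)germacra-1(10),4,11(13)-trien-9-one
Conditions: 4-nitrobenzoic acid, PPh3, DIAD, toluene, 0 °C to rt
Reagents that add atoms: 4-nitrobenzoic acid, O=C(O)c1ccc(cc1)[N+](=O)[O-]
Why: Mitsunobu reaction, in which the oxyphosphonium derivative of the α-ketol is displaced by 4-nitrobenzoate in an SN2 step that is accelerated by the adjacent carbonyl and inverts C8 from R to S.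

Step 17
Reactants: 27 8S 4-nitrobenzoate
Product: 28 (1(10)Z,4Z,6R,7R,8S)-8-hydroxy-6,12-bis(PMB-oxy)-14-(TBDPS-oxy)germacra-1(10),4,11(13)-trien-9-one
Conditions: K2CO3 (0.2 equiv), MeOH, 0 °C
Reagents that add atoms: none
Why: Mild transesterification of the activated 4-nitrobenzoate should release the 8S α-ketol (hydroxyl cis to the C7 arm) at a temperature low enough to avoid epimerisation through the enediol.

Step 18
Reactants: 28 8S α-ketol
Product: 29 (1(10)Z,4Z,6R,7S,8S)-8-(MOM-oxy)-6,12-bis(PMB-oxy)-14-(TBDPS-oxy)germacra-1(10),4,11(13)-trien-9-one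
Conditions: MOMCl, iPr2NEt, Bu4NI (cat.), CH2Cl2, 0 °C to rt
Reagents that add atoms: chloromethyl methyl ether, COCCl
Why: Alkylation of the only free hydroxyl gives an acetal ether that can chelate zinc in step 19 and keeps O8 out of the later lactonisation.

Step 19
Reactants: 29 8-MOM-oxy enone
Product: 30 (1(10)Z,4Z,6R,7S,8S,9R)-8-(MOM-oxy)-6,12-bis(PMB-oxy)-14-(TBDPS-oxy)germacra-1(10),4,11(13)-trien-9-ol
Conditions: Zn(BH4)2, Et2O, −20 °C; aq NH4Cl
Reagents that add atoms: none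
Why: Chelation-controlled 1,2-reduction, in which zinc bridges the C9 carbonyl and the C8 MOM-oxy oxygen and hydride is delivered to the face of the five-membered chelate opposite C7, which should set 9R with O9 cis to O8.

Step 20
Reactants: 30 C9 alcohol
Product: 31 (1(10)Z,4Z,6R,7S,8S,9R)-8-(MOM-oxy)-6,12-bis(PMB-oxy)-14-(TBDPS-oxy)germacra-1(10),4,11(13)-trien-9-yl acetate
Conditions: Ac2O, pyridine, DMAP (cat.), CH2Cl2, rt
Reagents that add atoms: acetic anhydride, CC(=O)OC(C)=O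
Why: Acylation of the only free hydroxyl, a secondary allylic alcohol, under nucleophilic catalysis.

Step 21
Reactants: 31 C9 acetate
Product: 32 (1(10)Z,4Z,6R,7S,8S,9R)-14-hydroxy-8-(MOM-oxy)-6,12-bis(PMB-oxy)germacra-1(10),4,11(13)-trien-9-yl acetate
Conditions: TBAF, AcOH (1:1), THF, rt
Reagents that add atoms: none
Why: Fluoride cleaves the silyl ether at C14, and buffering with acetic acid should prevent acetyl migration from O9.

Step 22
Reactants: 32 C14 alcohol; 33 (S)-2-methylbutanoic acid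
Product: 34 (1(10)Z,4Z,6R,7S,8S,9R)-9-acetoxy-8-(MOM-oxy)-6,12-bis(PMB-oxy)germacra-1(10),4,11(13)-trien-14-yl (2S)-2-methylbutanoate
Conditions: EDC·HCl, DMAP (cat.), CH2Cl2, 0 °C
Reagents that add atoms: none
Why: Steglich esterification of the primary allylic alcohol at 0 °C, where the α-stereocentre of the acid should not be enolised.

Step 23
Reactants: 34 bis-PMB ether
Product: 35 (1(10)Z,4Z,6R,7S,8S,9R)-9-acetoxy-6,12-dihydroxy-8-(MOM-oxy)germacra-1(10),4,11(13)-trien-14-yl (2S)-2-methylbutanoate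
Conditions: DDQ (2.5 equiv), CH2Cl2/pH 7 buffer, 0 °C
Reagents that add atoms: none
Why: Oxidative cleavage of both PMB ethers by DDQ through their benzylic oxocarbenium ions, with the MOM, acetate and ester groups inert.

Step 24
Reactants: 35 O6/O12 diol
Product: 38 (1(10)Z,4Z,6R,7S,8S,9R)-9-acetoxy-8-(MOM-oxy)-14-[(2S)-2-methylbutanoyloxy]germacra-1(10),4,11(13)-trien-12,6-olide, via hydroxy enal 36 (not isolated), via lactol 37 (not isolated)
Conditions: TEMPO (20 mol %), PhI(OAc)2 (2.5 equiv), CH2Cl2, rt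
Reagents that add atoms: none
Why: TEMPO/PhI(OAc)2 oxidation is selective for the primary allylic alcohol, the enal 36 is trapped by the C6 hydroxyl as lactol 37 and this is oxidised on to the trans-fused α-methylene γ-lactone, while the masked O8 cannot compete for a C12–O8 lactone and the secondary allylic C6 alcohol is not oxidised to the enone.

Step 25
Reactants: 38 MOM-protected lactone
Product: 39 (1(10)Z,4Z,6R,7R,8S,9R)-9-acetoxy-8-hydroxy-14-[(2S)-2-methylbutanoyloxy]germacra-1(10),4,11(13)-trien-12,6-olide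
Conditions: Me2BBr (3 equiv), CH2Cl2, −78 °C; then aq NaHCO3/THF
Reagents that add atoms: none
Why: Me2BBr cleaves the MOM acetal at −78 °C by bromide attack on the activated O–CH2–O unit, conditions under which the allylic esters, the acetate and the α-methylene lactone should be preserved.

**Compound list**
1 | ethyl 2-oxocyclohexane-1-carboxylate | CCOC(=O)C1CCCCC1=O | starting material
2 | tert-butyl D-valinate | CC(C)[C@@H](N)C(=O)OC(C)(C)C | starting material
3 | ethyl 2-{[(2R)-1-tert-butoxy-3-methyl-1-oxobutan-2-yl]amino}cyclohex-1-ene-1-carboxylate | CCOC(=O)C1=C(N[C@H](C(C)C)C(=O)OC(C)(C)C)CCCC1 | intermediate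
4 | N-lithio derivative of 3 (lithium aza-enolate) | CCOC(=O)C1=C(N([Li])[C@H](C(C)C)C(=O)OC(C)(C)C)CCCC1 | intermediate
5 | ethyl (1S)-2-{[(2R)-1-tert-butoxy-3-methyl-1-oxobutan-2-yl]imino}-1-methylcyclohexane-1-carboxylate | CCOC(=O)[C@@]1(C)CCCCC1=N[C@H](C(C)C)C(=O)OC(C)(C)C | intermediate
6 | ethyl (1S)-1-methyl-2-oxocyclohexane-1-carboxylate | CCOC(=O)[C@@]1(C)CCCCC1=O | intermediate
7 | ethyl (1S)-1-methyl-2-oxocyclohex-3-ene-1-carboxylate | CCOC(=O)[C@@]1(C)CCC=CC1=O | intermediate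
8 | ethyl (1S)-3-(hydroxymethyl)-1-methyl-2-oxocyclohex-3-ene-1-carboxylate | CCOC(=O)[C@@]1(C)CCC=C(CO)C1=O | intermediate
9 | ethyl (1S)-1-methyl-2-oxo-3-[(TBDPS-oxy)methyl]cyclohex-3-ene-1-carboxylate | CCOC(=O)[C@@]1(C)CCC=C(CO[Si](c2ccccc2)(c2ccccc2)C(C)(C)C)C1=O | intermediate
10 | 2-bromoprop-2-en-1-ol | OCC(Br)=C | starting material
11 | 2-bromoprop-2-en-1-yl 4-methoxybenzyl ether | C=C(Br)COCc1ccc(OC)cc1 | intermediate
12 | (E)-1,2-bis(tributylstannyl)ethene | CCCC[Sn](CCCC)(CCCC)/C=C/[Sn](CCCC)(CCCC)CCCC | starting material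
13 | tributyl[(1E)-3-[(PMB-oxy)methyl]buta-1,3-dien-1-yl]stannane | CCCC[Sn](CCCC)(CCCC)/C=C/C(=C)COCc1ccc(OC)cc1 | intermediate
14 | [(1E)-3-[(PMB-oxy)methyl]buta-1,3-dien-1-yl]lithium | [Li]/C=C/C(=C)COCc1ccc(OC)cc1 | intermediate
15 | [(1E)-3-[(PMB-oxy)methyl]buta-1,3-dien-1-yl]magnesium bromide | Br[Mg]/C=C/C(=C)COCc1ccc(OC)cc1 | intermediate
16 | ethyl (1S,2S)-2-hydroxy-1-methyl-2-[(1E)-3-[(PMB-oxy)methyl]buta-1,3-dien-1-yl]-3-[(TBDPS-oxy)methyl]cyclohex-3-ene-1-carboxylate (OH cis to CH3) | O[C@@]1(/C=C/C(=C)COCc2ccc(OC)cc2)C(CO[Si](c2ccccc2)(c2ccccc2)C(C)(C)C)=CCC[C@]1(C)C(=O)OCC | intermediate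
17 | ethyl (1S,2S)-1-methyl-2-[(1E)-3-[(PMB-oxy)methyl]buta-1,3-dien-1-yl]-3-[(TBDPS-oxy)methyl]-2-(TMS-oxy)cyclohex-3-ene-1-carboxylate | C[Si](C)(C)O[C@@]1(/C=C/C(=C)COCc2ccc(OC)cc2)C(CO[Si](c2ccccc2)(c2ccccc2)C(C)(C)C)=CCC[C@]1(C)C(=O)OCC | intermediate
18 | {(1R,2R)-1-methyl-2-[(1E)-3-[(PMB-oxy)methyl]buta-1,3-dien-1-yl]-3-[(TBDPS-oxy)methyl]-2-(TMS-oxy)cyclohex-3-en-1-yl}methanol | C[Si](C)(C)O[C@@]1(/C=C/C(=C)COCc2ccc(OC)cc2)C(CO[Si](c2ccccc2)(c2ccccc2)C(C)(C)C)=CCC[C@]1(C)CO | intermediate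
19 | (1S,2S)-1-methyl-2-[(1E)-3-[(PMB-oxy)methyl]buta-1,3-dien-1-yl]-3-[(TBDPS-oxy)methyl]-2-(TMS-oxy)cyclohex-3-ene-1-carbaldehyde | C[Si](C)(C)O[C@@]1(/C=C/C(=C)COCc2ccc(OC)cc2)C(CO[Si](c2ccccc2)(c2ccccc2)C(C)(C)C)=CCC[C@]1(C)C=O | intermediate
20 | (5R,6R)-5-[(E)-2-iodoethenyl]-5-methyl-6-[(1E)-3-[(PMB-oxy)methyl]buta-1,3-dien-1-yl]-1-[(TBDPS-oxy)methyl]-6-(TMS-oxy)cyclohex-1-ene | C[Si](C)(C)O[C@@]1(/C=C/C(=C)COCc2ccc(OC)cc2)C(CO[Si](c2ccccc2)(c2ccccc2)C(C)(C)C)=CCC[C@]1(C)/C=C/I | intermediate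
21 | 4-methoxybenzyl alcohol | COc1ccc(CO)cc1 | starting material
22 | (5R,6R)-5-methyl-5-[(E)-2-(PMB-oxy)ethenyl]-6-[(1E)-3-[(PMB-oxy)methyl]buta-1,3-dien-1-yl]-1-[(TBDPS-oxy)methyl]-6-(TMS-oxy)cyclohex-1-ene | C[Si](C)(C)O[C@@]1(/C=C/C(=C)COCc2ccc(OC)cc2)C(CO[Si](c2ccccc2)(c2ccccc2)C(C)(C)C)=CCC[C@]1(C)/C=C/OCc1ccc(OC)cc1 | intermediate
23 | (1R,6R)-6-methyl-6-[(E)-2-(PMB-oxy)ethenyl]-1-[(1E)-3-[(PMB-oxy)methyl]buta-1,3-dien-1-yl]-2-[(TBDPS-oxy)methyl]cyclohex-2-en-1-ol | O[C@@]1(/C=C/C(=C)COCc2ccc(OC)cc2)C(CO[Si](c2ccccc2)(c2ccccc2)C(C)(C)C)=CCC[C@]1(C)/C=C/OCc1ccc(OC)cc1 | intermediate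
24 | potassium alkoxide of 23 | [K+].[O-][C@@]1(/C=C/C(=C)COCc2ccc(OC)cc2)C(CO[Si](c2ccccc2)(c2ccccc2)C(C)(C)C)=CCC[C@]1(C)/C=C/OCc1ccc(OC)cc1 | intermediate
25 | potassium (1(10)Z,4Z,6R,7S)-6,12-bis(PMB-oxy)-14-(TBDPS-oxy)germacra-1(10),4,8,11(13)-tetraen-9-olate (C8=C9 ring-E, C7 trans to C10) | [K+].COc1ccc(CO[C@@H]2/C=C(/C)CC/C=C(/CO[Si](c3ccccc3)(c3ccccc3)C(C)(C)C)\C([O-])=C\[C@H]2C(=C)COCc4ccc(OC)cc4)cc1 | intermediate
26 | (1(10)Z,4Z,6R,7R,8R)-8-hydroxy-6,12-bis(PMB-oxy)-14-(TBDPS-oxy)germacra-1(10),4,11(13)-trien-9-one (8-OH trans to the C7 arm) | COc1ccc(CO[C@@H]2/C=C(/C)CC/C=C(/CO[Si](c3ccccc3)(c3ccccc3)C(C)(C)C)C(=O)[C@H](O)[C@H]2C(=C)COCc4ccc(OC)cc4)cc1 | intermediate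
27 | (1(10)Z,4Z,6R,7S,8S)-8-(4-nitrobenzoyloxy)-6,12-bis(PMB-oxy)-14-(TBDPS-oxy)germacra-1(10),4,11(13)-trien-9-one | COc1ccc(CO[C@@H]2/C=C(/C)CC/C=C(/CO[Si](c3ccccc3)(c3ccccc3)C(C)(C)C)C(=O)[C@@H](OC(=O)c3ccc(cc3)[N+](=O)[O-])[C@H]2C(=C)COCc4ccc(OC)cc4)cc1 | intermediate
28 | (1(10)Z,4Z,6R,7R,8S)-8-hydroxy-6,12-bis(PMB-oxy)-14-(TBDPS-oxy)germacra-1(10),4,11(13)-trien-9-one (8-OH cis to the C7 arm) | COc1ccc(CO[C@@H]2/C=C(/C)CC/C=C(/CO[Si](c3ccccc3)(c3ccccc3)C(C)(C)C)C(=O)[C@@H](O)[C@H]2C(=C)COCc4ccc(OC)cc4)cc1 | intermediate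
29 | (1(10)Z,4Z,6R,7S,8S)-8-(MOM-oxy)-6,12-bis(PMB-oxy)-14-(TBDPS-oxy)germacra-1(10),4,11(13)-trien-9-one | COc1ccc(CO[C@@H]2/C=C(/C)CC/C=C(/CO[Si](c3ccccc3)(c3ccccc3)C(C)(C)C)C(=O)[C@@H](OCOC)[C@H]2C(=C)COCc4ccc(OC)cc4)cc1 | intermediate
30 | (1(10)Z,4Z,6R,7S,8S,9R)-8-(MOM-oxy)-6,12-bis(PMB-oxy)-14-(TBDPS-oxy)germacra-1(10),4,11(13)-trien-9-ol | COc1ccc(CO[C@@H]2/C=C(/C)CC/C=C(/CO[Si](c3ccccc3)(c3ccccc3)C(C)(C)C)[C@@H](O)[C@@H](OCOC)[C@H]2C(=C)COCc4ccc(OC)cc4)cc1 | intermediate
31 | (1(10)Z,4Z,6R,7S,8S,9R)-8-(MOM-oxy)-6,12-bis(PMB-oxy)-14-(TBDPS-oxy)germacra-1(10),4,11(13)-trien-9-yl acetate | COc1ccc(CO[C@@H]2/C=C(/C)CC/C=C(/CO[Si](c3ccccc3)(c3ccccc3)C(C)(C)C)[C@@H](OC(C)=O)[C@@H](OCOC)[C@H]2C(=C)COCc4ccc(OC)cc4)cc1 | intermediate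
32 | (1(10)Z,4Z,6R,7S,8S,9R)-14-hydroxy-8-(MOM-oxy)-6,12-bis(PMB-oxy)germacra-1(10),4,11(13)-trien-9-yl acetate | COc1ccc(CO[C@@H]2/C=C(/C)CC/C=C(/CO)[C@@H](OC(C)=O)[C@@H](OCOC)[C@H]2C(=C)COCc4ccc(OC)cc4)cc1 | intermediate
33 | (S)-2-methylbutanoic acid | CC[C@H](C)C(=O)O | starting material
34 | (1(10)Z,4Z,6R,7S,8S,9R)-9-acetoxy-8-(MOM-oxy)-6,12-bis(PMB-oxy)germacra-1(10),4,11(13)-trien-14-yl (2S)-2-methylbutanoate | COc1ccc(CO[C@@H]2/C=C(/C)CC/C=C(/COC(=O)[C@@H](C)CC)[C@@H](OC(C)=O)[C@@H](OCOC)[C@H]2C(=C)COCc4ccc(OC)cc4)cc1 | intermediate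
35 | (1(10)Z,4Z,6R,7S,8S,9R)-9-acetoxy-6,12-dihydroxy-8-(MOM-oxy)germacra-1(10),4,11(13)-trien-14-yl (2S)-2-methylbutanoate | O[C@@H]1/C=C(/C)CC/C=C(/COC(=O)[C@@H](C)CC)[C@@H](OC(C)=O)[C@@H](OCOC)[C@H]1C(=C)CO | intermediate
36 | (1(10)Z,4Z,6R,7S,8S,9R)-9-acetoxy-6-hydroxy-8-(MOM-oxy)-12-oxogermacra-1(10),4,11(13)-trien-14-yl (2S)-2-methylbutanoate (hydroxy enal) | O[C@@H]1/C=C(/C)CC/C=C(/COC(=O)[C@@H](C)CC)[C@@H](OC(C)=O)[C@@H](OCOC)[C@H]1C(=C)C=O | intermediate
37 | 12,6-lactol of 36 (C12 epimers) | C=C1C(O)O[C@@H]2/C=C(/C)CC/C=C(/COC(=O)[C@@H](C)CC)[C@@H](OC(C)=O)[C@@H](OCOC)[C@@H]12 | intermediate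
38 | (1(10)Z,4Z,6R,7S,8S,9R)-9-acetoxy-8-(MOM-oxy)-14-[(2S)-2-methylbutanoyloxy]germacra-1(10),4,11(13)-trien-12,6-olide | C=C1C(=O)O[C@@H]2/C=C(/C)CC/C=C(/COC(=O)[C@@H](C)CC)[C@@H](OC(C)=O)[C@@H](OCOC)[C@@H]12 | intermediate
39 | (1(10)Z,4Z,6R,7R,8S,9R)-9-acetoxy-8-hydroxy-14-[(2S)-2-methylbutanoyloxy]germacra-1(10),4,11(13)-trien-12,6-olide | C=C1C(=O)O[C@@H]2/C=C(/C)CC/C=C(/COC(=O)[C@@H](C)CC)[C@@H](OC(C)=O)[C@@H](O)[C@@H]12 | target

**Step count and risks**
Total step count: 25. Longest linear sequence: 23 steps (1–5, then 8–25); steps 6 and 7 are the side branch.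

Step 15. The oxidation of the ring enolate in the strongly basic flask may not be clean: part of the enolate may add to the sulfonimine that the oxidant leaves behind or be protonated before oxygen transfer, and excess amide base consumes oxaziridine. A share of rearrangement through the alternative chair would show as the 4E isomer. The fallback decouples the two events. It sets out from 23: the same base and crown ether, then an acetic acid quench at −78 °C, should give the ring-expanded C9 ketone without C8 oxygen F1. LiN(SiMe3)2 and Et3SiCl convert it into the C8=C9 triethylsilyl enol ether F2. Rubottom oxidation with dimethyldioxirane (acetone/CH2Cl2, −78 °C) and a mild acid work-up should then give ketol 26, since the same peripheral face is used. The route is rejoined at 26 and continues with step 16. Should the ketol obtained be the 8S epimer 28, steps 16 and 17 are dropped.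

Step 16. The SN2 displacement at C8 has to pass a carbon flanked by the branched C7, so it may be slow and give way to elimination toward C7 or to esterification with retention through an acyloxyphosphonium ion. The base of step 17 could also equilibrate C8 through the enediol. The fallback replaces substitution by enolate protonation. It sets out from 26: MOMCl and iPr2NEt give the 8R MOM ether F3. KN(SiMe3)2 in THF at −78 °C gives its C8=C9 potassium enolate F4, which is protonated at −78 °C with 2,6-di-tert-butyl-4-methylphenol. The proton should enter on the same peripheral face that the oxygen used in step 15, so the MOM-oxy group is pushed to the 8S side. This comes back to the route at 29 and continues with step 19.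

Step 13. Oxidative addition and alkoxide exchange at the neopentyl-type vinyl iodide may be slow at 80 °C. Prolonged heating with carbonate can also strip the tertiary silyl ether and release the alkoxide, which would start the rearrangement early. The fallback works at room temperature through boron. It sets out from aldehyde 19: a Takai-type olefination with Cl2CHB(pin), CrCl2 and LiI in THF should give the E-alkenyl pinacol boronate F5. Chan–Lam coupling of F5 with 21 (Cu(OAc)2, Et3N, rt, air) should form the E enol ether with retention. It comes back to the route at 22, with step 12 bypassed.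

**Further compounds**
F1 | step 15 | (1(10)Z,4Z,6R,7S)-6,12-bis(PMB-oxy)-14-(TBDPS-oxy)germacra-1(10),4,11(13)-trien-9-one | COc1ccc(CO[C@@H]2/C=C(/C)CC/C=C(/CO[Si](c3ccccc3)(c3ccccc3)C(C)(C)C)C(=O)C[C@H]2C(=C)COCc4ccc(OC)cc4)cc1
F2 | step 15 | (1(10)Z,4Z,6R,7S)-6,12-bis(PMB-oxy)-14-(TBDPS-oxy)-9-(triethylsilyloxy)germacra-1(10),4,8,11(13)-tetraene (C8=C9 geometry as formed) | COc1ccc(CO[C@@H]2/C=C(/C)CC/C=C(/CO[Si](c3ccccc3)(c3ccccc3)C(C)(C)C)C(O[Si](CC)(CC)CC)=C[C@H]2C(=C)COCc4ccc(OC)cc4)cc1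
F3 | step 16 | (1(10)Z,4Z,6R,7S,8R)-8-(MOM-oxy)-6,12-bis(PMB-oxy)-14-(TBDPS-oxy)germacra-1(10),4,11(13)-trien-9-one | COc1ccc(CO[C@@H]2/C=C(/C)CC/C=C(/CO[Si](c3ccccc3)(c3ccccc3)C(C)(C)C)C(=O)[C@H](OCOC)[C@H]2C(=C)COCc4ccc(OC)cc4)cc1
F4 | step 16 | potassium (1(10)Z,4Z,6R,7S)-8-(MOM-oxy)-6,12-bis(PMB-oxy)-14-(TBDPS-oxy)germacra-1(10),4,8,11(13)-tetraen-9-olate | [K+].COc1ccc(CO[C@@H]2/C=C(/C)CC/C=C(/CO[Si](c3ccccc3)(c3ccccc3)C(C)(C)C)C([O-])=C(OCOC)[C@H]2C(=C)COCc4ccc(OC)cc4)cc1
F5 | step 13 | (5R,6R)-5-methyl-6-[(1E)-3-[(PMB-oxy)methyl]buta-1,3-dien-1-yl]-5-[(E)-2-(4,4,5,5-tetramethyl-1,3,2-dioxaborolan-2-yl)ethenyl]-1-[(TBDPS-oxy)methyl]-6-(TMS-oxy)cyclohex-1-ene | C[Si](C)(C)O[C@@]1(/C=C/C(=C)COCc2ccc(OC)cc2)C(CO[Si](c2ccccc2)(c2ccccc2)C(C)(C)C)=CCC[C@]1(C)/C=C/B1OC(C)(C)C(C)(C)O1
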